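1. I started from the product. In the autumn run it read 90.7% at 2.00 d and 90.7% at 5.00 d, with reagent charged at 0.90 equiv, so I booked one mole of reagent to each mole of product.

in all of them: free catalyst 0.2 mol%; second catalyst 0.2 mol%
- dawn: substrate 1.5 M; reagent 0.90 equiv; the very flask that is asked about, followed so far
- autumn: substrate 0.75 M; reagent 0.90 equiv; run made earlier
- flask: substrate 1.5 M; reagent 0.900 equiv; time 5.0 d

- dawn (time / h: open intermediate / %, product / %, substrate / %): 0.500: 24.9, 9.3, 61.7; 1.33: 43.4, 29.1, 29.0; 2.50: 43.1, 46.1, 11.3; 4.00: 35.6, 63.6, 3.2; 6.00: 25.1, 74.3, 0.6; 8.00: 16.4, 82.0, 0; 10.0: 13.6, 85.9, 0.1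
- autumn (time / d: open intermediate / %, product / %, substrate / %): 0.625: 17.8, 80.2, 0; 1.25: 10.0, 89.4, 1.1; 2.00: 10.1, 90.7, 0; 3.00: 9.8, 89.6, 1.7; 4.00: 9.9, 89.9, 0; 5.00: 9.1, 90.7, 0

(scatter of a reading: 1 percentage point)

- time, not beyond 5.0 d, at which the flask holds most open intermediate
- the amount of open intermediate, in percent of the substrate charged, at that time
- earliest time at which at least nineteen twentieths of that best amount are there, in d
- latest time at which they still are, in d

2. I then balanced the books against the substrate. Reagent, the limiting reagent here, covers 0.900 equiv of each mole of substrate. The uncovered part is 10.0%, which I called the stranded share: one minus the equivalents of reagent, the part of the substrate charged to which no reagent is booked. The autumn run read 10.1% and 9.1% of open intermediate at those same times.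

3. Each reading then has one running entry: c(open intermediate) is the charge less c(substrate) and c(product). In the dawn run at 10.0 h, product read 85.9%, so by the ledger reagent for 4.1 percentage points of the substrate charged remained to be booked, and open intermediate read 13.6%.

4. One small entry stayed open: the second catalyst, charged at 0.2 mol%, might hold some of the material.

5. My reckoning for the flask was an end near 10.0%. The dawn run, which is this same flask, had already read 43.4% at 1.33 h, more than the stranded share. So I placed the maximum early.

6. The forecast gave 44% at 0.08 d, with the asked level held from 0.052 d to 0.12 d. Its ground was: “So the maximum is the early one, not a late one.”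

    substrate + free catalyst → free catalyst + open intermediate (k = 5.00 /M/min)
    second catalyst + open intermediate ⇌ catalyst intermediate (K = 63.0 /M, k = 89.0 /M/min)
    reagent + catalyst intermediate → second catalyst + product (k = 1.80 /M/min)

The flask reached 43.5% at 0.0803 d and held the asked level from 0.0554 d to 0.113 d, in agreement with the forecast. At 5.00 d it held 9.82% of open intermediate, 0.18 points under the stranded share, while catalyst intermediate, at 90.3% of the second catalyst charged, held 0.181% of the substrate charged. The forecast's numbers belong to this recipe: the neighbour charged with 0.360 equiv of reagent has a stranded share of 64.0%, ended with 63.8% of open intermediate, and had a best of 71.7%.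

Readings and results are simulated for substances that don't exist; noise was put on by code.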